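**Retrosynthetic overview**

1. Numbering: ring B is C6–C1–C2(Cl)–C3(Br, CH3)–C4–C5 and ring A is C6–C7(=C14H2)–C8–C9(OAc)–C10(Br)–C11(CH3)2. The C2 chloride and C3 bromide are traced back to a C2=C3 alkene (epoxide, chloride opening at C2, tertiary alcohol to bromide).
2. Ring A (C7 methylene, C9 acetate, C10 bromide) is traced back to a C7 carbonyl/C9 enol ether, a dimedone-type vinylogous ester: silylmethyl addition with carbonyl transposition, C10 bromination, desilylative deconjugation, reduction, acetylation.
3. The strategy rests on ring B being a 4-methylcyclohex-3-ene (C6–C1–C2=C3(CH3)–C4–C5) attached to ring A only through the quaternary spiro carbon C6. This is the pattern a carbon nucleophile gives when it closes on the far end of a C1–C2–C3 linalyl-type allyl cation.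
4. Key disconnection C6–C1: the C6 enolate of the vinylogous ester and a palladium π-allyl generated from a tertiary C3 methyl carbonate, cyclising at the unsubstituted terminus C1.
5. Ring order: ring A comes intact from dimedone (C7–C11). The side chain comes from a four-carbon ketal halide (C5, C4, C3, C3-methyl) and vinylmagnesium bromide (C2, C1). Ring B is closed in the key step.

Key step: step 6

Assumption: the sense of induction of the diphosphine in step 6 cannot be predicted with confidence; the (S,S) ligand is written, and its enantiomer is used instead if it should deliver the other configuration at C6.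

**Route**

Step 1
Reactants: 1 dimedone
Product: 2 3-isobutoxy-5,5-dimethylcyclohex-2-en-1-one
Conditions: iBuOH, TsOH·H2O (cat.), toluene, reflux, Dean–Stark trap
Reagents that add atoms: isobutanol CC(C)CO
Why: Acid-catalysed condensation of the enolised symmetric 1,3-dione with the alcohol (vinylogous Fischer esterification) is driven by azeotropic removal of water and creates no stereocentre.

Step 2
Reactants: 3 2-(2-bromoethyl)-2-methyl-1,3-dioxolane
Product: 4 2-(2-iodoethyl)-2-methyl-1,3-dioxolane
Conditions: NaI, acetone, reflux
Reagents that add atoms: sodium iodide [Na+].[I-]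
Why: Finkelstein exchange, driven by precipitation of NaBr, turns the sluggish primary bromide into the iodide needed to alkylate a hindered enolate.

Step 3
Reactants: 2 3-isobutoxy-5,5-dimethylcyclohex-2-en-1-one; 4 2-(2-iodoethyl)-2-methyl-1,3-dioxolane
Product: 6 3-isobutoxy-5,5-dimethyl-6-[2-(2-methyl-1,3-dioxolan-2-yl)ethyl]cyclohex-2-en-1-one (racemic), via lithium enolate 5 (not isolated)
Conditions: LiN(iPr)2, THF, −78 °C; then 4, DMPU, −78 → 23 °C
Reagents that add atoms: none
Why: Kinetic α′-deprotonation of the vinylogous ester and SN2 alkylation of the enolate by the primary iodide (Stork–Danheiser alkylation) should give the monoalkylated product, whose C6 centre is racemic and is erased in step 6.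

Step 4
Reactants: 6 3-isobutoxy-5,5-dimethyl-6-[2-(2-methyl-1,3-dioxolan-2-yl)ethyl]cyclohex-2-en-1-one
Product: 7 3-isobutoxy-5,5-dimethyl-6-(3-oxobutyl)cyclohex-2-en-1-one (racemic)
Conditions: PPTS, acetone/H2O, 50 °C
Reagents that add atoms: water O
Why: Mild acid-catalysed acetal hydrolysis frees the methyl ketone, while the isobutyl vinylogous ester, which needs stronger aqueous acid, should survive; no stereocentre is formed.

Step 5
Reactants: 7 3-isobutoxy-5,5-dimethyl-6-(3-oxobutyl)cyclohex-2-en-1-one; 8 vinylmagnesium bromide
Product: 10 5-(4-isobutoxy-6,6-dimethyl-2-oxocyclohex-3-en-1-yl)-3-methylpent-1-en-3-yl methyl carbonate (all stereoisomers), via bromomagnesium alkoxide 9 (not isolated)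
Conditions: CH2=CHMgBr, THF, −78 → 0 °C; then ClCO2Me, 0 → 23 °C
Reagents that add atoms: methyl chloroformate COC(=O)Cl
Why: Grignard 1,2-addition goes to the unhindered methyl ketone rather than the deactivated, α-branched vinylogous ester carbonyl, and the tertiary alkoxide is acylated in the same flask; the new C3 centre forms without control and is erased on ionisation in step 6.

Step 6
Reactants: 10 5-(4-isobutoxy-6,6-dimethyl-2-oxocyclohex-3-en-1-yl)-3-methylpent-1-en-3-yl methyl carbonate
Product: 12 (6S)-9-isobutoxy-3,11,11-trimethylspiro[5.5]undeca-2,8-dien-7-one, via lithium enolate 11 (not isolated)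
Conditions: LiN(iPr)2, THF, −78 °C; then Pd2(dba)3 (2.5 mol %), (S,S)-N,N′-(cyclohexane-1,2-diyl)bis[2-(diphenylphosphino)benzamide] (6 mol %), THF, −78 → 0 °C
Reagents that add atoms: none
Why: Proposed new method: zerovalent palladium ionises the tertiary allylic carbonate to a 1,1-disubstituted η3-allyl complex spanning C1–C2–C3, loss of CO2 from the methyl carbonate makes this irreversible, and the preformed lithium C6 enolate attacks the unsubstituted terminus C1 on the face away from the metal; the closest known reaction type is the palladium-catalysed asymmetric allylic alkylation of preformed lithium enolates of α-substituted cyclic ketones, here run as a ring closure. Ring B closes in a 6-endo mode with respect to the allyl unit (an SN2′ relationship to the carbonate), which needs the π-allyl isomer carrying the C4 tether anti at C3; that isomer arises directly from one rotamer of the carbonate and by η3–η1–η3 exchange, and leaves the C2=C3 alkene inside the ring. The only new stereocentre is quaternary C6, and it is set by which face of the planar enolate meets the allyl terminus inside the chiral pocket of the C2-symmetric diphosphine, since both stereocentres of 10 are erased before the bond forms. The step needs C1 over C3 attack (C3 attack would give a cyclobutane at the hindered terminus), C- over O-alkylation (O-attack would give an eight-membered enol ether) and α′- over γ-enolisation (kinetic amide base at −78 °C); it also needs the intramolecular closure to outrun elimination of the π-allyl to a diene, which the short two-carbon tether should favour.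

Step 7
Reactants: 12 (6S)-9-isobutoxy-3,11,11-trimethylspiro[5.5]undeca-2,8-dien-7-one
Product: 14 (6S)-3,11,11-trimethyl-7-[(trimethylsilyl)methyl]spiro[5.5]undeca-2,7-dien-9-one, via tertiary carbinol 13 (not isolated)
Conditions: Me3SiCH2Li, CeCl3, THF, −78 °C; then 1 M HCl, THF, 0 °C
Reagents that add atoms: (trimethylsilyl)methyllithium C[Si](C)(C)C[Li]; water O
Why: The organocerium reagent adds 1,2 to the hindered C7 carbonyl without γ-deprotonation, and brief cold aqueous acid triggers the Stork–Danheiser transposition (carbonyl now at C9, alkene C7=C8) before Peterson elimination or protodesilylation can compete; the C7 carbinol centre of 13 is destroyed and C6 is untouched (its descriptor stays S).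

Step 8
Reactants: 14 (6S)-3,11,11-trimethyl-7-[(trimethylsilyl)methyl]spiro[5.5]undeca-2,7-dien-9-one
Product: 17 (6R,10R)-10-bromo-3,11,11-trimethyl-7-[(trimethylsilyl)methyl]spiro[5.5]undeca-2,7-dien-9-one, via lithium dienolate 15 (not isolated), via C10 epimer mixture 16 (not isolated)
Conditions: LiN(iPr)2, THF, −78 °C; NBS, −78 °C; then Et3N (0.2 equiv.), CH2Cl2, 23 °C
Reagents that add atoms: N-bromosuccinimide O=C1CCC(=O)N1Br
Why: Kinetic α′-deprotonation of the 3-substituted cyclohexenone gives the cross-conjugated dienolate, which NBS brominates at C10; since C10 then carries the only α-hydrogen (C8 is sp2, C11 is quaternary, so neither elimination nor Favorskii closure is open), the amine should equilibrate the epimers towards the one with pseudo-equatorial bromine in the ring A half-chair that keeps the C5 arm pseudo-axial and the flatter C1–C2(sp2) arm beside the CH2SiMe3 group, expected to be 10R, and the minor epimer is separated and recycled (the C6 descriptor changes to R by priority only).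

Step 9
Reactants: 17 (6R,10R)-10-bromo-3,11,11-trimethyl-7-[(trimethylsilyl)methyl]spiro[5.5]undeca-2,7-dien-9-one
Product: 18 (6R,10R)-10-bromo-3,11,11-trimethyl-7-methylidenespiro[5.5]undec-2-en-9-one
Conditions: Bu4NF, AcOH, THF, −78 → 0 °C
Reagents that add atoms: none
Why: Fluoride attacks silicon of the vinylogous α-silyl ketone and releases the exocyclic dienolate, which acetic acid protonates kinetically at the α-carbon C8 (deconjugative protonation), so the alkene ends as the C7 methylene; the buffered medium should leave the C10 bromide and its configuration untouched.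

Step 10
Reactants: 18 (6R,10R)-10-bromo-3,11,11-trimethyl-7-methylidenespiro[5.5]undec-2-en-9-one
Product: 19 (6R,9S,10R)-10-bromo-3,11,11-trimethyl-7-methylidenespiro[5.5]undec-2-en-9-ol
Conditions: LiBH(sBu)3, THF, −78 °C; then H2O
Reagents that add atoms: none
Why: In the ring A chair with equatorial C10 bromine the axial approach to C9 is blocked by the axial C11 methyl (as in 3,3,5-trimethylcyclohexanone), so the bulky hydride attacks equatorially and should give the axial 9S alcohol cis to bromine (substrate-controlled diastereoselective reduction).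

Step 11
Reactants: 19 (6R,9S,10R)-10-bromo-3,11,11-trimethyl-7-methylidenespiro[5.5]undec-2-en-9-ol
Product: 20 (6R,9S,10R)-10-bromo-3,11,11-trimethyl-7-methylidenespiro[5.5]undec-2-en-9-yl acetate
Conditions: Ac2O, pyridine, DMAP (cat.), CH2Cl2, 23 °C
Reagents that add atoms: acetic anhydride CC(=O)OC(C)=O
Why: DMAP-catalysed acylation of the secondary alcohol, with no stereochemical change.

Step 12
Reactants: 20 (6R,9S,10R)-10-bromo-3,11,11-trimethyl-7-methylidenespiro[5.5]undec-2-en-9-yl acetate
Product: 21 (2R,3S,6R,9S,10R)-10-bromo-2,3-epoxy-3,11,11-trimethyl-7-methylidenespiro[5.5]undecan-9-yl acetate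
Conditions: 1,2:4,5-di-O-isopropylidene-β-D-erythro-2,3-hexodiulo-2,6-pyranose (30 mol %), KHSO5 (as 2KHSO5·KHSO4·K2SO4), K2CO3, Bu4NHSO4, MeCN/CH2(OMe)2/aq. Na2B4O7 buffer (pH 10.5), 0 °C
Reagents that add atoms: potassium peroxymonosulfate [K+].[O-]S(=O)(=O)OO
Why: Shi epoxidation through the spiro dioxirane transition state should place oxygen on the ring B face anti to C7, which is the face this catalyst selects in 1-substituted cyclohexenes and also the less hindered one because C7 and its methylene screen the other, giving the 2R,3S epoxide, while the hindered 1,1-disubstituted C7 methylene is a poor substrate for this catalyst.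

Step 13
Reactants: 21 (2R,3S,6R,9S,10R)-10-bromo-2,3-epoxy-3,11,11-trimethyl-7-methylidenespiro[5.5]undecan-9-yl acetate
Product: 22 (2S,3S,6R,9S,10R)-10-bromo-2-chloro-3-hydroxy-3,11,11-trimethyl-7-methylidenespiro[5.5]undecan-9-yl acetate
Conditions: LiCl, AcOH, THF, 23 → 40 °C
Reagents that add atoms: lithium chloride [Li+].[Cl-]
Why: Acid-assisted SN2 opening of the trisubstituted epoxide by chloride at the secondary carbon C2 (trans-diaxial, Fürst–Plattner rule) should invert C2 to 2S and leave the tertiary C3–O bond intact, anti to the new chlorine.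

Step 14
Reactants: 22 (2S,3S,6R,9S,10R)-10-bromo-2-chloro-3-hydroxy-3,11,11-trimethyl-7-methylidenespiro[5.5]undecan-9-yl acetate
Product: 23 9-acetylisoobtusol, (2S,3S,6R,9S,10R)-3,10-dibromo-2-chloro-3,11,11-trimethyl-7-methylidenespiro[5.5]undecan-9-yl acetate
Conditions: Me2C=C(Br)NMe2, CH2Cl2, 0 → 23 °C
Reagents that add atoms: 1-bromo-N,N,2-trimethylprop-1-en-1-amine CC(C)=C(Br)N(C)C
Why: The α-bromo enamine turns the tertiary alcohol into an alkoxy-iminium bromide under neutral conditions (no free HBr, so the methylene and the acetate should survive), and SN1 substitution with anchimeric assistance by the anti C2 chlorine (chloronium opened by bromide at the tertiary carbon) should give the C3 bromide with retention, trans to chlorine.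

**Compound list**

1 | dimedone (5,5-dimethylcyclohexane-1,3-dione) | CC1(C)CC(=O)CC(=O)C1 | starting material
2 | 3-isobutoxy-5,5-dimethylcyclohex-2-en-1-one | CC(C)COC1=CC(=O)CC(C)(C)C1 | intermediate
3 | 2-(2-bromoethyl)-2-methyl-1,3-dioxolane | CC1(CCBr)OCCO1 | starting material
4 | 2-(2-iodoethyl)-2-methyl-1,3-dioxolane | CC1(CCI)OCCO1 | intermediate
5 | lithium 5-isobutoxy-3,3-dimethylcyclohexa-1,5-dien-1-olate (α′-enolate of 2, not isolated) | [Li]OC1=CC(C)(C)CC(OCC(C)C)=C1 | intermediate
6 | 3-isobutoxy-5,5-dimethyl-6-[2-(2-methyl-1,3-dioxolan-2-yl)ethyl]cyclohex-2-en-1-one (racemic) | CC(C)COC1=CC(=O)C(CCC2(C)OCCO2)C(C)(C)C1 | intermediate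
7 | 3-isobutoxy-5,5-dimethyl-6-(3-oxobutyl)cyclohex-2-en-1-one (racemic) | CC(C)COC1=CC(=O)C(CCC(C)=O)C(C)(C)C1 | intermediate
8 | vinylmagnesium bromide | C=C[Mg]Br | starting material
9 | bromomagnesium alkoxide of the tertiary allylic alcohol from 7 (stereoisomer mixture, not isolated) | CC(C)COC1=CC(=O)C(CCC(C)(O[Mg]Br)C=C)C(C)(C)C1 | intermediate
10 | 5-(4-isobutoxy-6,6-dimethyl-2-oxocyclohex-3-en-1-yl)-3-methylpent-1-en-3-yl methyl carbonate (stereoisomer mixture) | CC(C)COC1=CC(=O)C(CCC(C)(OC(=O)OC)C=C)C(C)(C)C1 | intermediate
11 | lithium C6 enolate of 10 (not isolated) | [Li]OC1=C(CCC(C)(OC(=O)OC)C=C)C(C)(C)CC(OCC(C)C)=C1 | intermediate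
12 | (6S)-9-isobutoxy-3,11,11-trimethylspiro[5.5]undeca-2,8-dien-7-one | O=C1C=C(OCC(C)C)CC(C)(C)[C@@]12CCC(C)=CC2 | intermediate
13 | (6S)-9-isobutoxy-3,11,11-trimethyl-7-[(trimethylsilyl)methyl]spiro[5.5]undeca-2,8-dien-7-ol (both C7 epimers, not isolated) | OC1(C[Si](C)(C)C)C=C(OCC(C)C)CC(C)(C)[C@@]12CCC(C)=CC2 | intermediate
14 | (6S)-3,11,11-trimethyl-7-[(trimethylsilyl)methyl]spiro[5.5]undeca-2,7-dien-9-one | C[Si](C)(C)CC1=CC(=O)CC(C)(C)[C@@]12CCC(C)=CC2 | intermediate
15 | lithium C9–C10 dienolate of 14 (not isolated) | C[Si](C)(C)CC1=CC(O[Li])=CC(C)(C)[C@@]12CCC(C)=CC2 | intermediate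
16 | 10-bromo-3,11,11-trimethyl-7-[(trimethylsilyl)methyl]spiro[5.5]undeca-2,7-dien-9-one, mixture of C10 epimers (not isolated) | C[Si](C)(C)CC1=CC(=O)C(Br)C(C)(C)[C@@]12CCC(C)=CC2 | intermediate
17 | (6R,10R)-10-bromo-3,11,11-trimethyl-7-[(trimethylsilyl)methyl]spiro[5.5]undeca-2,7-dien-9-one | C[Si](C)(C)CC1=CC(=O)[C@H](Br)C(C)(C)[C@@]12CCC(C)=CC2 | intermediate
18 | (6R,10R)-10-bromo-3,11,11-trimethyl-7-methylidenespiro[5.5]undec-2-en-9-one | C=C1CC(=O)[C@H](Br)C(C)(C)[C@@]12CCC(C)=CC2 | intermediate
19 | (6R,9S,10R)-10-bromo-3,11,11-trimethyl-7-methylidenespiro[5.5]undec-2-en-9-ol | C=C1C[C@H](O)[C@H](Br)C(C)(C)[C@@]12CCC(C)=CC2 | intermediate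
20 | (6R,9S,10R)-10-bromo-3,11,11-trimethyl-7-methylidenespiro[5.5]undec-2-en-9-yl acetate | C=C1C[C@H](OC(C)=O)[C@H](Br)C(C)(C)[C@@]12CCC(C)=CC2 | intermediate
21 | (2R,3S,6R,9S,10R)-10-bromo-2,3-epoxy-3,11,11-trimethyl-7-methylidenespiro[5.5]undecan-9-yl acetate | C=C1C[C@H](OC(C)=O)[C@H](Br)C(C)(C)[C@@]12CC[C@]3(C)O[C@@H]3C2 | intermediate
22 | (2S,3S,6R,9S,10R)-10-bromo-2-chloro-3-hydroxy-3,11,11-trimethyl-7-methylidenespiro[5.5]undecan-9-yl acetate | C=C1C[C@H](OC(C)=O)[C@H](Br)C(C)(C)[C@@]12CC[C@](C)(O)[C@@H](Cl)C2 | intermediate
23 | 9-acetylisoobtusol, (2S,3S,6R,9S,10R)-3,10-dibromo-2-chloro-3,11,11-trimethyl-7-methylidenespiro[5.5]undecan-9-yl acetate | C=C1C[C@H](OC(C)=O)[C@H](Br)C(C)(C)[C@@]12CC[C@](C)(Br)[C@@H](Cl)C2 | target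

**Step count and risks**

Total step count: 14. Longest linear sequence: 13 steps (dimedone to the target; step 2 is a one-step side branch).

Steps most likely to fail:

- **Step 6 (proposed new method).** The ring closure may be outrun by elimination of the π-allyl complex to a diene or by proton transfer, and the ligand may not distinguish the two enolate faces well enough. The fallback uses known chemistry, sets out from 2 and returns at 12. Alkylation of the lithium enolate of 2 with 4-bromo-2-methylbut-1-ene (LiN(iPr)2, NaI cat., DMPU) should give 3-isobutoxy-5,5-dimethyl-6-(3-methylbut-3-enyl)cyclohex-2-en-1-one F1. Enolisation (LiN(iPr)2, TMEDA) and O-acylation with allyl chloroformate should give the allyl enol carbonate F2. Palladium-catalysed enantioselective decarboxylative allylic alkylation (Pd2(dba)3, (R)-4-tert-butyl-2-[2-(diphenylphosphino)phenyl]-4,5-dihydrooxazole, or its antipode if needed) should set the quaternary centre in the (6S)-6-allyl ketone F3. Ring-closing metathesis with the second-generation Grubbs catalyst then joins the allyl and methallyl-type ends to the trisubstituted ring B alkene of 12.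

- **Step 8.** Deprotonation may stray to the silylmethyl group, and the thermodynamic preference between the C10 epimers may be too small to be useful. The fallback sets out from the unequilibrated mixture 16 and returns at 19. Desilylative deconjugation of 16 as in step 9 should give 18 together with its (6R,10S) epimer F4. Reduction under catalyst control ((R)-2-methyl-CBS-oxazaborolidine, catecholborane, toluene, −78 °C; Corey–Bakshi–Shibata reduction) should fix C9 as S in both. For 18 this agrees with its own equatorial-attack preference and gives 19, while F4 is the mismatched case and gives the (6R,9S,10S) trans-bromohydrin F5, which is removed by chromatography.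

- **Step 14.** The tertiary carbinol may ionise without help from chlorine, leading to elimination or loss of configuration at C3, or the cation may be captured by the C7 methylene. The SN2 opening before it (step 13) may also be slow, because the C2 face syn to C7 is screened by the C7 methylene. The fallback sets out from 21 and returns at 23; it brings chlorine in at C3 and lets it migrate. Anhydrous HCl (1 equiv., Et2O/CH2Cl2, −78 °C) should open the epoxide at the tertiary carbon with inversion to the (2R,3R) 3-chloro-2-hydroxy compound F6. Tf2O with 2,6-di-tert-butylpyridine should give the C2 triflate F7. On warming with Bu4NBr, the anti C3 chlorine should displace the triflate to a chloronium ion on the C7 face, which bromide opens at the tertiary carbon C3. The result is a 1,2-chlorine shift with bromide capture that gives the 2S chloride and 3S bromide of 23.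

**Further compounds**

F1 | step 6 | 3-isobutoxy-5,5-dimethyl-6-(3-methylbut-3-enyl)cyclohex-2-en-1-one (racemic) | CC(C)COC1=CC(=O)C(CCC(C)=C)C(C)(C)C1
F2 | step 6 | allyl 5-isobutoxy-3,3-dimethyl-2-(3-methylbut-3-enyl)cyclohexa-1,5-dien-1-yl carbonate | C=CCOC(=O)OC1=C(CCC(C)=C)C(C)(C)CC(OCC(C)C)=C1
F3 | step 6 | (6S)-6-allyl-3-isobutoxy-5,5-dimethyl-6-(3-methylbut-3-enyl)cyclohex-2-en-1-one | O=C1C=C(OCC(C)C)CC(C)(C)[C@@]1(CC=C)CCC(C)=C
F4 | step 8 | (6R,10S)-10-bromo-3,11,11-trimethyl-7-methylidenespiro[5.5]undec-2-en-9-one | C=C1CC(=O)[C@@H](Br)C(C)(C)[C@@]12CCC(C)=CC2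
F5 | step 8 | (6R,9S,10S)-10-bromo-3,11,11-trimethyl-7-methylidenespiro[5.5]undec-2-en-9-ol | C=C1C[C@H](O)[C@@H](Br)C(C)(C)[C@@]12CCC(C)=CC2
F6 | step 14 | (2R,3R,6R,9S,10R)-10-bromo-3-chloro-2-hydroxy-3,11,11-trimethyl-7-methylidenespiro[5.5]undecan-9-yl acetate | C=C1C[C@H](OC(C)=O)[C@H](Br)C(C)(C)[C@@]12CC[C@@](C)(Cl)[C@H](O)C2
F7 | step 14 | (2R,3R,6R,9S,10R)-10-bromo-3-chloro-3,11,11-trimethyl-7-methylidene-2-(trifluoromethylsulfonyloxy)spiro[5.5]undecan-9-yl acetate | C=C1C[C@H](OC(C)=O)[C@H](Br)C(C)(C)[C@@]12CC[C@@](C)(Cl)[C@H](OS(=O)(=O)C(F)(F)F)C2
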